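**Plan**

1. The target is read as a (2S)-7,3',4'-trihydroxyflavan joined 2,4-trans (upper C4 R) through C4 to C8 of (−)-epigallocatechin (lower C2 R, C3 R).
2. Cuts, in retrosynthetic order: the eight benzyl ethers; the interflavan C4–C8 bond (flavan-4-ol cation plus the epigallocatechin ring A); the aryl ether bond O1–C8a of the upper ring C; the two carbinol C–H bonds (back to a 1,3-diketone); the central C–C bond of the diketone (Claisen).
3. Enabling feature: C8a of the upper ring A lies ortho to the C4a–C4 arm and meta to the C7 oxygen. With fluorine at C8a, only the C2 oxygen (O1) can reach it (six-membered transition state); the C4 oxygen cannot (four-membered). Ring C therefore closes without differentiating the two hydroxyls, and the surviving C4–OH, para to O7 across ring A, becomes the leaving group for the later union.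
4. Forward order: rings A and B are joined as a diketone, both carbinols are set, ring C is closed through O1–C8a, the lower flavan-3-ol is attached at C4, and the benzyl groups are removed.
5. Stereochemistry: upper C2 comes from catalyst-controlled transfer hydrogenation and is retained because its C–O bond is never broken; upper C4 comes from attack on the planar C4 cation anti to the 2-aryl group; lower C2 and C3 come from natural (−)-epigallocatechin.

Key step: step 4

Assumption: the fluorinated hydroxyacetophenone, the dibenzylated methyl benzoate, (−)-epigallocatechin and benzyl bromide are taken as purchasable; the 2,4-trans relation of the upper unit is the one encoded in the target SMILES.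

**Step 1**
Reactants: 1 1-(2-fluoro-4-hydroxyphenyl)ethan-1-one
Product: 2 1-[4-(benzyloxy)-2-fluorophenyl]ethan-1-one
Conditions: BnBr (1.1 equiv), K2CO3 (1.5 equiv), acetone, reflux
Reagents that add atoms: benzyl bromide, BrCc1ccccc1
Why: Williamson etherification of the phenoxide; masking the phenol keeps ring A from being deactivated as a phenoxide in the later fluoride displacement.

**Step 2**
Reactants: 2 1-[4-(benzyloxy)-2-fluorophenyl]ethan-1-one; 3 methyl 3,4-bis(benzyloxy)benzoate
Product: 4 1-[4-(benzyloxy)-2-fluorophenyl]-3-[3,4-bis(benzyloxy)phenyl]propane-1,3-dione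
Conditions: LiN(SiMe3)2 (2.5 equiv), THF, −78 °C to rt; then 1 M aq. HCl
Reagents that add atoms: none
Why: Crossed Claisen condensation of the methyl ketone enolate with the non-enolisable ester, driven by deprotonation of the diketone; it is kept at or below room temperature so that the enolate oxygen should not yet displace the ortho fluoride.

**Step 3**
Reactants: 4 1-[4-(benzyloxy)-2-fluorophenyl]-3-[3,4-bis(benzyloxy)phenyl]propane-1,3-dione
Product: 6 (1S,3S)-1-[4-(benzyloxy)-2-fluorophenyl]-3-[3,4-bis(benzyloxy)phenyl]propane-1,3-diol, via (3S)-hydroxy ketone 5 (not isolated)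
Conditions: RuCl(p-cymene)[(S,S)-TsDPEN] (2 mol %), HCO2H/Et3N (5:2), DMF, 40 °C
Reagents that add atoms: none
Why: Noyori–Ikariya asymmetric transfer hydrogenation of a 1,3-diaryl-1,3-diketone; each aryl ketone should be reduced under catalyst control to the (S)-carbinol (same sense as acetophenone to (S)-1-phenylethanol), giving the anti (1S,3S) diol and thereby the future C2.

**Step 4**
Reactants: 6 (1S,3S)-1-[4-(benzyloxy)-2-fluorophenyl]-3-[3,4-bis(benzyloxy)phenyl]propane-1,3-diol
Product: 7 (2S,4S)-7-(benzyloxy)-2-[3,4-bis(benzyloxy)phenyl]-3,4-dihydro-2H-chromen-4-ol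
Conditions: KOt-Bu (2.5 equiv), degassed DMSO (0.02 M), argon, 70 °C; then H2O
Reagents that add atoms: none
Why: The dialkoxide forms, and the oxygen on the carbinol next to ring B (the future O1) adds to the fluorine-bearing carbon of ring A (the future C8a, ortho to the side arm and meta to the benzyloxy group) to give a Meisenheimer-type adduct that expels fluoride, an intramolecular addition–elimination SNAr. The closest known reaction type is the alkoxide/aryl fluoride ring closure used to build chromans and flavan cores with ring A as the electrophile. Ring C closes in a 6-exo-trig mode at C8a. No new stereocentre is formed: C2 keeps its configuration because its C–O bond is never broken (the benzylic cation that erodes C2 in closures through O1–C2 is avoided), and C4 is untouched. The step needs chemoselectivity between the two alkoxides and no intermolecular arylation: only O1 can reach C8a through a six-membered transition state, the C4 oxygen would have to form a four-membered ring, and dilution suppresses intermolecular displacement. If base-induced loss of HF (C8–H lies between F and OBn) gave the C8–C8a aryne instead, the tether and the adjacent alkoxy group would direct the same oxygen to the same carbon.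

**Step 5**
Reactants: 8 (−)-epigallocatechin
Product: 9 (2R,3R)-5,7-bis(benzyloxy)-2-[3,4,5-tris(benzyloxy)phenyl]-3,4-dihydro-2H-chromen-3-ol
Conditions: BnBr (5.5 equiv), K2CO3 (6 equiv), DMF, argon, −10 °C to rt
Reagents that add atoms: benzyl bromide, BrCc1ccccc1
Why: Williamson etherification of the five phenols, which carbonate deprotonates while the secondary 3-OH stays protonated; low temperature and exclusion of oxygen should limit C2 epimerisation and oxidation of the pyrogallol ring.

**Step 6**
Reactants: 7 (2S,4S)-7-(benzyloxy)-2-[3,4-bis(benzyloxy)phenyl]-3,4-dihydro-2H-chromen-4-ol; 9 (2R,3R)-5,7-bis(benzyloxy)-2-[3,4,5-tris(benzyloxy)phenyl]-3,4-dihydro-2H-chromen-3-ol (3 equiv)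
Product: 11 (2R,3R)-5,7-bis(benzyloxy)-8-{(2S,4R)-7-(benzyloxy)-2-[3,4-bis(benzyloxy)phenyl]-3,4-dihydro-2H-chromen-4-yl}-2-[3,4,5-tris(benzyloxy)phenyl]-3,4-dihydro-2H-chromen-3-ol, via flavan-4-yl cation 10 (not isolated)
Conditions: BF3·OEt2 (0.3 equiv), CH2Cl2, 4 Å molecular sieves, −40 to 0 °C
Reagents that add atoms: none
Why: Biomimetic SN1 Friedel–Crafts union: the C4–OH ionises with loss of water to a cation stabilised by O1 (ortho) and O7 (para), C8 of 9 (less hindered and more nucleophilic than C6, which is flanked by two benzyloxy groups) should attack it pseudo-axially, anti to the pseudo-equatorial 2-aryl group, setting the 2,4-trans (4R) centre; excess 9 suppresses self-condensation.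

**Step 7**
Reactants: 11 (2R,3R)-5,7-bis(benzyloxy)-8-{(2S,4R)-7-(benzyloxy)-2-[3,4-bis(benzyloxy)phenyl]-3,4-dihydro-2H-chromen-4-yl}-2-[3,4,5-tris(benzyloxy)phenyl]-3,4-dihydro-2H-chromen-3-ol
Product: 12 (2R,3R)-8-[(2S,4R)-2-(3,4-dihydroxyphenyl)-7-hydroxy-3,4-dihydro-2H-chromen-4-yl]-2-(3,4,5-trihydroxyphenyl)-3,4-dihydro-2H-chromene-3,5,7-triol
Conditions: H2 (1 atm), Pd(OH)2/C, THF/MeOH/H2O, rt
Reagents that add atoms: none
Why: Hydrogenolysis of the eight aryl benzyl ethers under the neutral conditions customary for benzylated proanthocyanidins, which should leave the cyclic C2–O bonds, the interflavan C–C bond and all four stereocentres untouched.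

**Compound list**

1 | 1-(2-fluoro-4-hydroxyphenyl)ethan-1-one | CC(=O)c1ccc(O)cc1F | starting material
2 | 1-[4-(benzyloxy)-2-fluorophenyl]ethan-1-one | CC(=O)c1ccc(OCc2ccccc2)cc1F | intermediate
3 | methyl 3,4-bis(benzyloxy)benzoate | COC(=O)c1ccc(OCc2ccccc2)c(OCc2ccccc2)c1 | starting material
4 | 1-[4-(benzyloxy)-2-fluorophenyl]-3-[3,4-bis(benzyloxy)phenyl]propane-1,3-dione | O=C(CC(=O)c1ccc(OCc2ccccc2)c(OCc2ccccc2)c1)c1ccc(OCc2ccccc2)cc1F | intermediate
5 | (3S)-3-[4-(benzyloxy)-2-fluorophenyl]-1-[3,4-bis(benzyloxy)phenyl]-3-hydroxypropan-1-one (not isolated) | O=C(C[C@H](O)c1ccc(OCc2ccccc2)cc1F)c1ccc(OCc2ccccc2)c(OCc2ccccc2)c1 | intermediate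
6 | (1S,3S)-1-[4-(benzyloxy)-2-fluorophenyl]-3-[3,4-bis(benzyloxy)phenyl]propane-1,3-diol | O[C@H](c1ccc(OCc2ccccc2)c(OCc2ccccc2)c1)C[C@H](O)c1ccc(OCc2ccccc2)cc1F | intermediate
7 | (2S,4S)-7-(benzyloxy)-2-[3,4-bis(benzyloxy)phenyl]-3,4-dihydro-2H-chromen-4-ol (2,4-cis) | O[C@H]1C[C@@H](c2ccc(OCc3ccccc3)c(OCc3ccccc3)c2)Oc2cc(OCc3ccccc3)ccc21 | intermediate
8 | (−)-epigallocatechin, (2R,3R)-2-(3,4,5-trihydroxyphenyl)-3,4-dihydro-2H-chromene-3,5,7-triol | Oc1cc(O)c2c(c1)O[C@H](c1cc(O)c(O)c(O)c1)[C@H](O)C2 | starting material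
9 | (2R,3R)-5,7-bis(benzyloxy)-2-[3,4,5-tris(benzyloxy)phenyl]-3,4-dihydro-2H-chromen-3-ol | c1ccccc1COc1cc(OCc2ccccc2)c2c(c1)O[C@H](c1cc(OCc3ccccc3)c(OCc3ccccc3)c(OCc3ccccc3)c1)[C@H](O)C2 | intermediate
10 | (2S)-7-(benzyloxy)-2-[3,4-bis(benzyloxy)phenyl]-3,4-dihydro-2H-chromen-4-ylium ion (not isolated) | [CH+]1C[C@@H](c2ccc(OCc3ccccc3)c(OCc3ccccc3)c2)Oc2cc(OCc3ccccc3)ccc21 | intermediate
11 | (2R,3R)-5,7-bis(benzyloxy)-8-{(2S,4R)-7-(benzyloxy)-2-[3,4-bis(benzyloxy)phenyl]-3,4-dihydro-2H-chromen-4-yl}-2-[3,4,5-tris(benzyloxy)phenyl]-3,4-dihydro-2H-chromen-3-ol | c1ccccc1COc1ccc2c(c1)O[C@H](c1ccc(OCc3ccccc3)c(OCc3ccccc3)c1)C[C@H]2c1c(OCc3ccccc3)cc(OCc3ccccc3)c2c1O[C@H](c1cc(OCc3ccccc3)c(OCc3ccccc3)c(OCc3ccccc3)c1)[C@H](O)C2 | intermediate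
12 | (2R,3R)-8-[(2S,4R)-2-(3,4-dihydroxyphenyl)-7-hydroxy-3,4-dihydro-2H-chromen-4-yl]-2-(3,4,5-trihydroxyphenyl)-3,4-dihydro-2H-chromene-3,5,7-triol | Oc1ccc2c(c1)O[C@H](c1ccc(O)c(O)c1)C[C@H]2c1c(O)cc(O)c2c1O[C@H](c1cc(O)c(O)c(O)c1)[C@H](O)C2 | target

**Step count and risks**

Total steps: 7. Longest linear sequence: 6 (steps 1, 2, 3, 4, 6, 7).

Steps most likely to fail:

Step 4. The electron-rich, unactivated aryl fluoride may resist displacement, or the hot dialkoxide may erode its carbinol centres by redox equilibration before ring closure. The fallback sets out from 4 and returns to the route at 7. Heating 4 with K2CO3 in DMF (100 °C) closes ring C at the diketone stage through the same O1–C8a bond, now as a carbonyl-activated SNAr of the enolate oxygen, to give 7-(benzyloxy)-2-[3,4-bis(benzyloxy)phenyl]-4H-chromen-4-one F1. Enantioselective hydrogenation of its C2–C3 double bond with the chiral N-heterocyclic carbene complex formed from Ru(cod)(2-methylallyl)2, a chiral imidazolinium tetrafluoroborate and KOt-Bu (H2, toluene) should give (2S)-7-(benzyloxy)-2-[3,4-bis(benzyloxy)phenyl]-2,3-dihydro-4H-chromen-4-one F2. NaBH4 (MeOH/THF, 0 °C) then reduces F2 by axial hydride delivery to the 2,4-cis alcohol 7.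

Step 6. The nucleophile may attack through C6 instead of C8, approach cis to the 2-aryl group, or the cation may be consumed by self-condensation with ring A of a second electrophile molecule. The fallback sets out from 7 and returns to the route at 12. Neutral hydrogenolysis of 7 (H2, Pd/C, EtOAc, NaHCO3, rt, stopped after three equivalents of H2) gives (2S,4S)-2-(3,4-dihydroxyphenyl)-3,4-dihydro-2H-chromene-4,7-diol F3. F3 is condensed with an excess of unprotected 8 in 0.1 M aqueous HCl at rt; with the free 7-OH the electrophile is the protonated para-quinone methide of the presumed biosynthesis, and this protecting-group-free flavan-4-ol/flavan-3-ol union is the established entry to 4→8-linked 2,4-trans dimers of this class. It gives 12 directly.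

Step 5. Exhaustive etherification may be spoiled by C-benzylation of the phloroglucinol ring, base-induced epimerisation at C2 through ring opening, or oxidative degradation of the pyrogallol ring. The fallback sets out from 7 and 8 and returns to the route at 12. Protection of the nucleophile is omitted: 7 is coupled with unprotected 8 (4 equiv) under BF3·OEt2 in dioxane/THF to give (2R,3R)-8-{(2S,4R)-7-(benzyloxy)-2-[3,4-bis(benzyloxy)phenyl]-3,4-dihydro-2H-chromen-4-yl}-2-(3,4,5-trihydroxyphenyl)-3,4-dihydro-2H-chromene-3,5,7-triol F4, which is debenzylated (H2, Pd(OH)2/C, THF/MeOH) to 12.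

**Further compounds**

F1 | step 4 | 7-(benzyloxy)-2-[3,4-bis(benzyloxy)phenyl]-4H-chromen-4-one | O=c1cc(-c2ccc(OCc3ccccc3)c(OCc3ccccc3)c2)oc2cc(OCc3ccccc3)ccc12
F2 | step 4 | (2S)-7-(benzyloxy)-2-[3,4-bis(benzyloxy)phenyl]-2,3-dihydro-4H-chromen-4-one | O=C1C[C@@H](c2ccc(OCc3ccccc3)c(OCc3ccccc3)c2)Oc2cc(OCc3ccccc3)ccc21
F3 | step 6 | (2S,4S)-2-(3,4-dihydroxyphenyl)-3,4-dihydro-2H-chromene-4,7-diol | O[C@H]1C[C@@H](c2ccc(O)c(O)c2)Oc2cc(O)ccc21
F4 | step 5 | (2R,3R)-8-{(2S,4R)-7-(benzyloxy)-2-[3,4-bis(benzyloxy)phenyl]-3,4-dihydro-2H-chromen-4-yl}-2-(3,4,5-trihydroxyphenyl)-3,4-dihydro-2H-chromene-3,5,7-triol | c1ccccc1COc1ccc2c(c1)O[C@H](c1ccc(OCc3ccccc3)c(OCc3ccccc3)c1)C[C@H]2c1c(O)cc(O)c2c1O[C@H](c1cc(O)c(O)c(O)c1)[C@H](O)C2
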